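Its constants were chosen freely; the flask was simulated.

Activator left over at the end of a closed flask is activator that met no starting material, and with starting material and activator charged at 0.30 M and 0.300 M, equal charges, that leftover equals the part of the starting material that was never activated.

    capture agent + activated form → trapped intermediate (k1 = 0.044 L mol⁻¹ min⁻¹)
    starting material + ring → side product (k2 = 0.010 L mol⁻¹ min⁻¹)
    activated form → ring (k3 = 0.90 min⁻¹)
    starting material + activated form → open dimer (k4 = 0.63 L mol⁻¹ min⁻¹)
    2 starting material → homo dimer (k5 = 0.12 L mol⁻¹ min⁻¹)
    starting material + activator → activated form (k6 = 0.059 L mol⁻¹ min⁻¹)

| flask | starting material | activator | capture agent | time | remark |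
|---|---|---|---|---|---|
| amber | 0.30 M | 0.300 M (fed, over 4.00 h) | 0.300 M | 4.0 h | all but activator at the start; activator goes in evenly over 4.00 h, the run ends at 4.0 h |
| ochre | 0.30 M | 0.300 M | 0.300 M |  | a single well-mixed tank run continuously and read at steady state, 4.0 h in it on average |
| red | 0.30 M | 0.300 M | 0.300 M | 4.0 h | everything together in a closed stirred flask, run for 4.0 h |
| blue | 0.30 M | 0.300 M | 0.300 M |  | a single well-mixed tank run continuously and read at steady state, 40.0 h in it on average |

- a species is counted by the starting material in it: one open dimer or homo dimer or side product counts as two
- for a step with 2 of a species take k times the square, and two of it per event
- the stated concentrations are those of everything mixed, before any reaction; amounts are the same in each set-up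
- the feed brings no volume worth counting
- run time (amber): 4.0 h

1. the set-up with the highest amount of ring at the outlet or at the end, in percent of the starting material put in ("none" if the first two lie within 2 percentage points) (amber / ochre / red / blue / none)
2. amount of ring at the outlet or at the end, in percent of the starting material put in, amber
3. amount of ring at the outlet or at the end, in percent of the starting material put in, ochre
4. amount of ring at the outlet or at the end, in percent of the starting material put in, red
5. amount of ring at the outlet or at the end, in percent of the starting material put in, blue

I first asked which constants had to be good. The capture constant could be rough: activated form closes to ring with a half-life of 0.0128 h, far shorter than 0.88 h by capture, so capture takes 1.47% of it. The constants of steps 3 and 4 enter as a correction, since open dimer competes with ring at 21.0% at the charged level. The constant of step 2 I left open: its weight hangs on the level of starting material in the tanks, and I did not have that level. The constants of steps 5 and 6 count in full, through the split (a selectivity factor), the rate at which homo dimer uses starting material over the rate at which activation uses it, here at the charges: 4.07.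

For red I integrated the ratio of those two rates from equal charges until starting material was gone. That left 63.3% of the activator, so 36.7% was activated. Taking half the charged level as typical, open dimer removes 10.5% of that, and ring comes to 32.9%. In amber, starting material's half-life by step 5 at the charge is 0.231 h, shorter than the 4.00 h of dosing, so I put amber below red. At a fixed dosing schedule, with a large split, ring should go inversely with the split. I did not solve the tanks.

The forecast gave amber 13.5%, ochre 34%, red 30%, below my figure, and blue 47%, naming blue, on the ground that “low starting-material concentration favours activation because it is first order in starting material while homo-dimerisation is second order”.

The simulation gave amber 10.7%, ochre 33.7%, red 30.7% and blue 47.0%, so blue stood highest, and red kept 65% of its activator. In amber, half of the homo dimer turnover was done by 0.178 h, when 4.45% of the activator had been dosed, and the split reached 0.059 at 4.00 h, far below the charged 4.07. One more flask like amber, with 0.75 M of starting material, has a split of 10.2; scaling amber's ring by the two splits gives 4.27%, and that flask gave 4.70%.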